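**Strategy.** Ring A is disconnected across its C1–C6 bond. The 4-alkylresorcinol (OH at C2 and C4, 1,1-dimethylallyl at C5, H at C6) is the folded form of a 1,3,5-tricarbonyl chain. That chain is stored as a 2,5-disubstituted 4-pyrone which already carries the quaternary carbon and the complete ring-B chroman. In one operation hydroxide unmasks the pyrone to a formyl diketone; its side-chain α-methylene (future C1) adds to the formyl carbon (future C6), and dehydration and enolisation deliver ring A and Kazinol D itself. The pyrone is assembled by enolate acylation of a Claisen-derived methoxymethylidene ketone with a ring-B pentanoyl chloride, followed by acid cyclodehydration.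

Key step: step 14

Remark: compounds 6 and 10 are taken as catalogue chemicals, and the ring-B phenol is carried as a TBS ether that the hydroxide of step 14 removes in the same flask, so that nothing follows the key step.

**Fragment A (steps 1–3)**

Step 1
Reactants: 1 prenol (3-methylbut-2-en-1-ol); 2 but-3-yn-2-one
Product: 3 (E)-4-[(3-methylbut-2-en-1-yl)oxy]but-3-en-2-one
Conditions: DABCO (10 mol%), CH2Cl2, 0 °C → rt
Reagents that add atoms: none
Why: Amine-catalysed oxa-Michael addition of the alcohol to the ynone should give the E β-alkoxy enone under thermodynamic control; no stereocentre is formed.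

Step 2
Reactants: 3 (E)-4-[(3-methylbut-2-en-1-yl)oxy]but-3-en-2-one
Product: 4 2-acetyl-3,3-dimethylpent-4-enal
Conditions: o-dichlorobenzene, 180 °C, sealed tube
Reagents that add atoms: none
Why: Thermal Claisen rearrangement of the allyl vinyl ether through a chair transition state, as known for 3-allyloxy enones, transposes the prenyl unit and creates the quaternary carbon; the new α-carbon is formed racemic and is void because 4 is enolised and becomes sp2 in step 3.

Step 3
Reactants: 4 2-acetyl-3,3-dimethylpent-4-enal
Product: 5 3-(methoxymethylidene)-4,4-dimethylhex-5-en-2-one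
Conditions: Me2SO4, K2CO3, acetone, 56 °C
Reagents that add atoms: dimethyl sulfate, COS(=O)(=O)OC
Why: O-alkylation of the hydroxymethylene-ketone enolate is the standard route to 3-substituted 4-methoxybut-3-en-2-ones; C-methylation would have to build a second quaternary carbon beside the first, and the less hindered formyl-derived oxygen reacts, which keeps the methyl ketone free.

**Fragment B (steps 4–11)**

Step 4
Reactants: 6 2-bromo-4-hydroxy-5-methoxybenzaldehyde (6-bromovanillin); 7 3-chloro-3-methylbut-1-yne
Product: 8 2-bromo-5-methoxy-4-[(2-methylbut-3-yn-2-yl)oxy]benzaldehyde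
Conditions: K2CO3, KI (cat.), CuI (cat.), DMF, 65 °C
Reagents that add atoms: none
Why: Copper-assisted Williamson-type O-alkylation of the phenoxide with the tertiary propargylic chloride is the usual entry to aryl 1,1-dimethylpropargyl ethers, and the phenol is the only acidic site.

Step 5
Reactants: 8 2-bromo-5-methoxy-4-[(2-methylbut-3-yn-2-yl)oxy]benzaldehyde
Product: 9 5-bromo-8-methoxy-2,2-dimethyl-2H-chromene-6-carbaldehyde
Conditions: N,N-diethylaniline, 190 °C
Reagents that add atoms: none
Why: Aromatic propargyl Claisen rearrangement, 1,5-hydrogen shift and oxa-6π electrocyclisation should give the 2,2-dimethylchromene; only one ortho carbon (the one next to C–Br) bears hydrogen, so the ring can close in one direction only and the whole ring-B substitution pattern is fixed without a regiochemical choice.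

Step 6
Reactants: 9 5-bromo-8-methoxy-2,2-dimethyl-2H-chromene-6-carbaldehyde; 10 (4-ethoxy-4-oxobutyl)triphenylphosphonium bromide
Product: 12 ethyl (4Z)-5-(5-bromo-8-methoxy-2,2-dimethyl-2H-chromen-6-yl)pent-4-enoate, via phosphorus ylide 11 (not isolated)
Conditions: NaN(SiMe3)2, THF, −78 °C → rt
Reagents that add atoms: none
Why: Wittig olefination with a non-stabilised ylide should give mainly the Z alkene and installs the full five-carbon chain at the ester oxidation level; the alkene geometry is erased in step 7.

Step 7
Reactants: 12 ethyl (4Z)-5-(5-bromo-8-methoxy-2,2-dimethyl-2H-chromen-6-yl)pent-4-enoate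
Product: 13 ethyl 5-(5-bromo-8-methoxy-2,2-dimethyl-3,4-dihydro-2H-chromen-6-yl)pentanoate
Conditions: H2 (1 atm), PtO2 (5 mol%), EtOAc, rt
Reagents that add atoms: none
Why: Heterogeneous hydrogenation over platinum should saturate the styrenyl side-chain alkene and the chromene C3=C4 bond before any prenyl group is present, while platinum, unlike palladium, is expected to leave the aryl bromide in place.

Step 8
Reactants: 13 ethyl 5-(5-bromo-8-methoxy-2,2-dimethyl-3,4-dihydro-2H-chromen-6-yl)pentanoate; 14 prenyl bromide (1-bromo-3-methylbut-2-ene)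
Product: 16 ethyl 5-[8-methoxy-2,2-dimethyl-5-(3-methylbut-2-en-1-yl)-3,4-dihydro-2H-chromen-6-yl]pentanoate, via prenylzinc bromide 15 (not isolated)
Conditions: 14, Zn dust, LiCl, THF, 0 °C → rt; then 13, Pd(OAc)2 (2 mol%), CPhos (4 mol%), THF, rt
Reagents that add atoms: none
Why: Negishi cross-coupling in which the CPhos ligand is known to make allylic zinc reagents couple at the unsubstituted terminus, so that the linear prenyl arene should form; the bulky electron-rich biarylphosphine permits oxidative addition at the doubly ortho-substituted bromide, and the organozinc tolerates the ester.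

Step 9
Reactants: 16 ethyl 5-[8-methoxy-2,2-dimethyl-5-(3-methylbut-2-en-1-yl)-3,4-dihydro-2H-chromen-6-yl]pentanoate
Product: 17 5-[8-hydroxy-2,2-dimethyl-5-(3-methylbut-2-en-1-yl)-3,4-dihydro-2H-chromen-6-yl]pentanoic acid
Conditions: EtSNa (6 equiv), DMF, 130 °C; then 1 M HCl, 0 °C
Reagents that add atoms: none
Why: Thiolate dealkylation (SN2 at the O-alkyl carbons) should cleave the aryl methyl ether and the ethyl ester in one operation under non-acidic conditions that spare the prenyl alkene and the tertiary chroman ether, which cannot undergo SN2 attack.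

Step 10
Reactants: 17 5-[8-hydroxy-2,2-dimethyl-5-(3-methylbut-2-en-1-yl)-3,4-dihydro-2H-chromen-6-yl]pentanoic acid
Product: 18 tert-butyldimethylsilyl 5-[8-(tert-butyldimethylsilyloxy)-2,2-dimethyl-5-(3-methylbut-2-en-1-yl)-3,4-dihydro-2H-chromen-6-yl]pentanoate
Conditions: TBSCl (2.5 equiv), imidazole (5 equiv), DMF, rt
Reagents that add atoms: tert-butyldimethylsilyl chloride, CC(C)(C)[Si](C)(C)Cl
Why: Imidazole-promoted silylation converts the phenol into its TBS ether and the acid into its TBS ester, which masks the phenol for the acylation and prepares the carboxyl group for neutral activation.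

Step 11
Reactants: 18 tert-butyldimethylsilyl 5-[8-(tert-butyldimethylsilyloxy)-2,2-dimethyl-5-(3-methylbut-2-en-1-yl)-3,4-dihydro-2H-chromen-6-yl]pentanoate
Product: 19 5-[8-(tert-butyldimethylsilyloxy)-2,2-dimethyl-5-(3-methylbut-2-en-1-yl)-3,4-dihydro-2H-chromen-6-yl]pentanoyl chloride
Conditions: (COCl)2 (1.2 equiv), DMF (cat.), CH2Cl2, 0 °C → rt; volatiles removed in vacuo
Reagents that add atoms: oxalyl chloride, ClC(=O)C(=O)Cl
Why: Silyl esters are converted into acid chlorides by the Vilsmeier reagent from oxalyl chloride and DMF under neutral conditions, the silicon leaving as TBSCl and no HCl being released, so the prenyl alkene and the aryl silyl ether should survive.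

**Union and ring A (steps 12–14)**

Step 12
Reactants: 5 3-(methoxymethylidene)-4,4-dimethylhex-5-en-2-one; 19 5-[8-(tert-butyldimethylsilyloxy)-2,2-dimethyl-5-(3-methylbut-2-en-1-yl)-3,4-dihydro-2H-chromen-6-yl]pentanoyl chloride
Product: 21 11-[8-(tert-butyldimethylsilyloxy)-2,2-dimethyl-5-(3-methylbut-2-en-1-yl)-3,4-dihydro-2H-chromen-6-yl]-4-(methoxymethylidene)-3,3-dimethylundec-1-ene-5,7-dione, via lithium enolate 20 (not isolated)
Conditions: 5 (2.2 equiv), LiN(SiMe3)2 (2.2 equiv), THF, −78 °C; then 19 (1.0 equiv), −78 °C; aq. NH4Cl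
Reagents that add atoms: none
Why: Kinetic deprotonation at the only enolisable position (the methyl group) and C-acylation of the lithium enolate by the acid chloride is the established Claisen-type acylation of β-methoxy enones; the second equivalent of enolate absorbs the acidic β-diketone proton and is recovered as 5.

Step 13
Reactants: 21 the methoxymethylidene β-diketone of step 12
Product: 22 2-{4-[8-(tert-butyldimethylsilyloxy)-2,2-dimethyl-5-(3-methylbut-2-en-1-yl)-3,4-dihydro-2H-chromen-6-yl]butyl}-5-(2-methylbut-3-en-2-yl)-4H-pyran-4-one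
Conditions: TsOH·H2O (10 mol%), toluene, 40 °C
Reagents that add atoms: none
Why: Acid-catalysed cyclodehydration, in which the diketone enol oxygen adds to the β-methoxy enone and methanol is eliminated, should give the 4-pyrone; a catalytic amount of sulfonic acid spares the prenyl alkene, the terminal vinyl group and the aryl silyl ether.

Step 14
Reactants: 22 the TBS-protected 4-pyrone of step 13
Product: 25 Kazinol D, via free-phenol pyrone 23 (not isolated), via formyl diketone 24 (not isolated)
Conditions: Ba(OH)2·8H2O (6 equiv), degassed 1,4-dioxane/H2O (3:1), Ar, 25 → 70 °C; then 1 M HCl to pH 5, 0 °C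
Reagents that add atoms: none
Why: Hydroxide first cleaves the aryl silyl ether (23) and then adds to the unsubstituted α-carbon C6 of the pyrone (attack at the alkylated C2 leads to the same chain); ring opening gives the barium enolate of formyl diketone 24, whose methylene α to the terminal ketone adds to the formyl carbon, and loss of water with enolisation of both ketones gives the resorcinol dianion, protonated on work-up. The closest known reaction type is the alkali-mediated conversion of 2,6-dialkyl-4-pyrones into orcinol-type resorcinols through the open triketone, the aldol folding of a poly-β-carbonyl chain; closure onto a formyl carbon is an extension of that precedent, and the quenched mixture should therefore be monitored for the deformylated 1,3-diketone. Ring A closes by a 6-(enolendo)-exo-trig aldol that forms the C1–C6 bond, and no stereocentre is created. The step needs chemoselectivity for this aldol over hydroxide-induced loss of the formyl carbon (retro-Claisen cleavage) and over re-closure to the pyrone. The substrate secures this because the side-chain methylene is the only enolisable carbon that can reach the formyl group through a six-membered transition state, the barium ion holds the tricarbonyl as a folded chelate with the formyl group largely masked as its enolate, the tert-alkyl group on the neighbouring carbon favours the folded rotamer, and aromatisation makes the closure the only irreversible path. Degassed solvent guards the electron-rich phenoxides against air oxidation.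

**Compound list**

1 | prenol (3-methylbut-2-en-1-ol) | CC(C)=CCO | starting material
2 | but-3-yn-2-one | CC(=O)C#C | starting material
3 | (E)-4-[(3-methylbut-2-en-1-yl)oxy]but-3-en-2-one | CC(=O)/C=C/OCC=C(C)C | intermediate
4 | 2-acetyl-3,3-dimethylpent-4-enal (racemic, largely the hydroxymethylene enol) | CC(=O)C(C=O)C(C)(C)C=C | intermediate
5 | 3-(methoxymethylidene)-4,4-dimethylhex-5-en-2-one (E/Z mixture, either isomer serves) | COC=C(C(C)=O)C(C)(C)C=C | intermediate
6 | 2-bromo-4-hydroxy-5-methoxybenzaldehyde (6-bromovanillin) | COc1cc(C=O)c(Br)cc1O | starting material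
7 | 3-chloro-3-methylbut-1-yne | CC(C)(Cl)C#C | starting material
8 | 2-bromo-5-methoxy-4-[(2-methylbut-3-yn-2-yl)oxy]benzaldehyde | COc1cc(C=O)c(Br)cc1OC(C)(C)C#C | intermediate
9 | 5-bromo-8-methoxy-2,2-dimethyl-2H-chromene-6-carbaldehyde | COc1cc(C=O)c(Br)c2C=CC(C)(C)Oc12 | intermediate
10 | (4-ethoxy-4-oxobutyl)triphenylphosphonium bromide | CCOC(=O)CCC[P+](c1ccccc1)(c1ccccc1)c1ccccc1.[Br-] | starting material
11 | ethyl 4-(triphenyl-λ5-phosphanylidene)butanoate (ylide, not isolated) | CCOC(=O)CCC=P(c1ccccc1)(c1ccccc1)c1ccccc1 | intermediate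
12 | ethyl (4Z)-5-(5-bromo-8-methoxy-2,2-dimethyl-2H-chromen-6-yl)pent-4-enoate (Z expected as main isomer) | CCOC(=O)CC/C=C\c1cc(OC)c2OC(C)(C)C=Cc2c1Br | intermediate
13 | ethyl 5-(5-bromo-8-methoxy-2,2-dimethyl-3,4-dihydro-2H-chromen-6-yl)pentanoate | CCOC(=O)CCCCc1cc(OC)c2OC(C)(C)CCc2c1Br | intermediate
14 | prenyl bromide (1-bromo-3-methylbut-2-ene) | CC(C)=CCBr | starting material
15 | (3-methylbut-2-en-1-yl)zinc bromide (not isolated) | CC(C)=CC[Zn]Br | intermediate
16 | ethyl 5-[8-methoxy-2,2-dimethyl-5-(3-methylbut-2-en-1-yl)-3,4-dihydro-2H-chromen-6-yl]pentanoate | CCOC(=O)CCCCc1cc(OC)c2OC(C)(C)CCc2c1CC=C(C)C | intermediate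
17 | 5-[8-hydroxy-2,2-dimethyl-5-(3-methylbut-2-en-1-yl)-3,4-dihydro-2H-chromen-6-yl]pentanoic acid | OC(=O)CCCCc1cc(O)c2OC(C)(C)CCc2c1CC=C(C)C | intermediate
18 | tert-butyldimethylsilyl 5-[8-(tert-butyldimethylsilyloxy)-2,2-dimethyl-5-(3-methylbut-2-en-1-yl)-3,4-dihydro-2H-chromen-6-yl]pentanoate | CC(C)(C)[Si](C)(C)OC(=O)CCCCc1cc(O[Si](C)(C)C(C)(C)C)c2OC(C)(C)CCc2c1CC=C(C)C | intermediate
19 | 5-[8-(tert-butyldimethylsilyloxy)-2,2-dimethyl-5-(3-methylbut-2-en-1-yl)-3,4-dihydro-2H-chromen-6-yl]pentanoyl chloride | ClC(=O)CCCCc1cc(O[Si](C)(C)C(C)(C)C)c2OC(C)(C)CCc2c1CC=C(C)C | intermediate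
20 | lithium 3-(methoxymethylidene)-4,4-dimethylhexa-1,5-dien-2-olate (not isolated) | [Li+].[O-]C(=C)C(=COC)C(C)(C)C=C | intermediate
21 | 11-[8-(tert-butyldimethylsilyloxy)-2,2-dimethyl-5-(3-methylbut-2-en-1-yl)-3,4-dihydro-2H-chromen-6-yl]-4-(methoxymethylidene)-3,3-dimethylundec-1-ene-5,7-dione (E/Z mixture, largely enolised) | COC=C(C(=O)CC(=O)CCCCc1cc(O[Si](C)(C)C(C)(C)C)c2OC(C)(C)CCc2c1CC=C(C)C)C(C)(C)C=C | intermediate
22 | 2-{4-[8-(tert-butyldimethylsilyloxy)-2,2-dimethyl-5-(3-methylbut-2-en-1-yl)-3,4-dihydro-2H-chromen-6-yl]butyl}-5-(2-methylbut-3-en-2-yl)-4H-pyran-4-one | C=CC(C)(C)c1coc(CCCCc2cc(O[Si](C)(C)C(C)(C)C)c3OC(C)(C)CCc3c2CC=C(C)C)cc1=O | intermediate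
23 | 2-{4-[8-hydroxy-2,2-dimethyl-5-(3-methylbut-2-en-1-yl)-3,4-dihydro-2H-chromen-6-yl]butyl}-5-(2-methylbut-3-en-2-yl)-4H-pyran-4-one (present as phenoxide, not isolated) | C=CC(C)(C)c1coc(CCCCc2cc(O)c3c(c2CC=C(C)C)CCC(C)(C)O3)cc1=O | intermediate
24 | 9-[8-hydroxy-2,2-dimethyl-5-(3-methylbut-2-en-1-yl)-3,4-dihydro-2H-chromen-6-yl]-2-(2-methylbut-3-en-2-yl)-3,5-dioxononanal (present as barium enolate, α-carbon not configurationally defined, not isolated) | O=CC(C(=O)CC(=O)CCCCc1cc(O)c2OC(C)(C)CCc2c1CC=C(C)C)C(C)(C)C=C | intermediate
25 | Kazinol D, 4-{3-[8-hydroxy-2,2-dimethyl-5-(3-methylbut-2-en-1-yl)-3,4-dihydro-2H-chromen-6-yl]propyl}-6-(2-methylbut-3-en-2-yl)benzene-1,3-diol | C=CC(C)(C)c1cc(CCCc2cc(O)c3c(c2CC=C(C)C)CCC(C)(C)O3)c(O)cc1O | target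

**Step count**

Total: 14 steps (fragment A, steps 1–3; fragment B, steps 4–11; union and ring A, steps 12–14).
Longest linear sequence: 11 steps (steps 4–14, from 6 to 25).

**Steps most likely to fail**

1. Step 14. Hydroxide may cleave the formyl carbon from the opened chain (retro-Claisen deformylation) faster than the side-chain enolate closes onto it, or the chain may simply re-close to the pyrone on acidification. The fallback sets out from 21, the open-chain enol ether made one step before the pyrone, and closes ring A without hydroxide and without a free aldehyde. Treatment of 21 with LiN(iPr)2 (2.5 equiv) in THF/DMPU (−78 → 25 °C) should give the 1,3-diketone dianion, whose second charge sits on the side-chain carbon, the only remaining enolisable position. This carbon closes on the methoxymethylidene carbon (anionic 6π closure, equivalent to a conjugate addition), and loss of methoxide with enolisation gives the ring-B silyl ether of Kazinol D F1. Bu4NF/AcOH (THF, 0 °C) then removes the silyl group and the route is rejoined at 25.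

2. Step 8. Oxidative addition at the doubly ortho-substituted, electron-rich C–Br bond may be slow, so that protodebromination takes over, or 1,3-transposition of the allylic zinc reagent may deliver the branched 1,1-dimethylallyl isomer. The fallback sets out from 13 and uses an allyl group, for which linear and branched isomers are identical. Stille coupling with allyltributylstannane (Pd(PPh3)4, CsF, 1,4-dioxane, 100 °C) should give ethyl 5-[8-methoxy-2,2-dimethyl-5-(prop-2-en-1-yl)-3,4-dihydro-2H-chromen-6-yl]pentanoate F2. Olefin cross-metathesis with excess 2-methylbut-2-ene (second-generation Grubbs catalyst, RuCl2(=CHPh)(PCy3)(H2IMes), CH2Cl2, 40 °C) then converts the allyl into the prenyl group and returns to the route at 16.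

3. Step 2. At the temperature that the vinylogous-ester Claisen rearrangement needs, fragmentation of the prenyl enol ether (retro-ene loss of isoprene) or a 1,3-shift to the linear C-prenyl isomer may compete with the [3,3] shift. The fallback sets out from 1 and sets the quaternary carbon by the easier unactivated aliphatic Claisen rearrangement. Prenol 1 is O-vinylated with vinyl acetate ([Ir(cod)Cl]2, Na2CO3, toluene, 100 °C) to 3-methylbut-2-en-1-yl vinyl ether F3, which rearranges (sealed tube, 140 °C) to 3,3-dimethylpent-4-enal F4. Condensation with morpholine (K2CO3, 0 °C → rt) gives the enamine 4-[(1E)-3,3-dimethylpenta-1,4-dien-1-yl]morpholine F5. Stork enamine C-acylation with acetyl chloride/Et3N (CH2Cl2, 0 °C) gives the enaminone 4,4-dimethyl-3-(morpholin-4-ylmethylidene)hex-5-en-2-one F6. Mild hydrolysis (aq. AcOH/NaOAc, THF) releases the β-keto aldehyde and the route is rejoined at 4.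

**Further compounds**

F1 | step 14 | 4-{3-[8-(tert-butyldimethylsilyloxy)-2,2-dimethyl-5-(3-methylbut-2-en-1-yl)-3,4-dihydro-2H-chromen-6-yl]propyl}-6-(2-methylbut-3-en-2-yl)benzene-1,3-diol | C=CC(C)(C)c1cc(CCCc2cc(O[Si](C)(C)C(C)(C)C)c3OC(C)(C)CCc3c2CC=C(C)C)c(O)cc1O
F2 | step 8 | ethyl 5-[8-methoxy-2,2-dimethyl-5-(prop-2-en-1-yl)-3,4-dihydro-2H-chromen-6-yl]pentanoate | CCOC(=O)CCCCc1cc(OC)c2OC(C)(C)CCc2c1CC=C
F3 | step 2 | 3-methylbut-2-en-1-yl vinyl ether | CC(C)=CCOC=C
F4 | step 2 | 3,3-dimethylpent-4-enal | C=CC(C)(C)CC=O
F5 | step 2 | 4-[(1E)-3,3-dimethylpenta-1,4-dien-1-yl]morpholine | C=CC(C)(C)/C=C/N1CCOCC1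
F6 | step 2 | 4,4-dimethyl-3-(morpholin-4-ylmethylidene)hex-5-en-2-one | CC(=O)C(=CN1CCOCC1)C(C)(C)C=C
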